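Which flask turns the largest share of what reacts into links by 2.5 h?

* ranking by share of links in all that became links or side product A or side product B, from high to low, at 2.5 h (epsilon / delta / eta / alpha / beta)
* the share of links in all that became links or side product A or side product B of the flask you put first, at 2.5 h
* the share of links in all that became links or side product A or side product B of the flask you put last, at 2.5 h

| setting | Friday's | epsilon | delta | eta | alpha | beta |
|---|---|---|---|---|---|---|
| first end groups | 18 mM | 5.0 mM | 80 mM | 10 mM | 12 mM | 18 mM |
| second end groups | 24 mM | 16.2 mM | 16.2 mM | 16.2 mM | 16.2 mM | 16.2 mM |
| remark | run made earlier |  |  |  |  |  |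
| time |  | 2.5 h | 2.5 h | 2.5 h | 2.5 h | 2.5 h |

Friday's run (percent of the first end groups charged)

| time / min | links / % | side product A / % |
|---|---|---|
| 2.50 | 2.1 | 0 |
| 8.00 | 6.5 | 0 |
| 15.0 | 10.9 | 0 |
| 20.0 | 11.0 | 1.5 |
| 30.0 | 13.0 | 0.7 |

(each reading ± 0.5 percentage points)

- percent here means first end groups units held: one side product B counts as two
- the earlier runs were read with a standard deviation of 0.5 percentage points

Why do links stall in Friday's run? They read 6.5 % at 8.00 min, and that pace held to 30.0 min would give 24.4 %. The reading there is 13.0 %, about half of that. Side product A reads 0.7 %, small beside the gap. So you should suspect that first end groups leave by a route these readings don't show.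

How would that loss move with the charges? My assumption is a step between two first end groups. Its time constant then shortens as [first end groups] rises, while the link step speeds up with [second end groups]. So the stalled link percent should scale as [second end groups]/[first end groups]. Friday's run gives the factor 0.0975, the link number, a selectivity factor of links over the loss.

Which flask leads? Epsilon has the highest ratio and delta the lowest. I expect links of 31.6 % in epsilon and 1.97 % in delta. The share divides links by what became links or side products, and that is at most the charge, so I expect each share to stand above these link figures; side product B was never read.

The forecast says epsilon > eta > alpha > beta > delta, with 24 % (15 % to 34 %) and 3.5 % (2 % to 6 %). Its ground: “That path is second order in first end groups, so it favours low charges.” The order matches mine, but my epsilon link figure stands above its value for the first flask's share.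

The flasks ran by these steps:

    first end groups + second end groups → links + released group (k = 33.0 M⁻¹ h⁻¹)
    first end groups + released group → side product A (k = 34.0 M⁻¹ h⁻¹)
    2 first end groups → homo dimer (k = 95.0 M⁻¹ h⁻¹)
    first end groups + links → side product B (k = 180 M⁻¹ h⁻¹)

The order is epsilon > eta > alpha > beta > delta, with 52.0 % for epsilon and 16.5 % for delta. Epsilon's share stands 28 points above the forecast. At 2.50 h epsilon holds homo dimer at 37.8 % of its charge, more than its links. Against the link number's 31.6 %, epsilon's links are 28.4 %; against 1.97 %, delta's are 2.47 %. Take a neighbour, epsilon with 20 mM of first end groups: the link number gives 7.90 %, and that flask holds links at 9.83 %.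

The runs were computed with constants of no real substance; noise was put on by code.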